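**Retrosynthetic overview**

1. Labels: ring A = spiro δ-lactone, B = cyclohexane, C = spiro tetrahydrofuran, D = tetrahydropyran, E = 1,3-dioxolane, F = γ-lactone; cage carbons: C-a = quaternary C(CH3) shared by C/D, C-b = CH(CH3) of D, C-c = CH alpha to the ring F carbonyl, C-d = O–CH shared by D/E/F, C-e = ketal C(CH3), C-f = orthoester carbon.
2. Last disconnection (rings D, E, F): the trioxa cage is the internal orthoester/ketal/lactone of a seco acid in which C-f is a spiro γ-lactone carbonyl, C-e a methyl ketone, C-d a secondary carbinol and the ring F carbonyl a free acid; acid closes the three rings together.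
3. Key disconnection (bonds C-a–C-b and C-c–C-d of ring D): three-component Michael–aldol coupling of the ring C lactone enolate, tert-butyl (E)-crotonate (C-b, C-c, ester) and 2,2-dimethoxypropanal (C-d, C-e). Enabling feature: in ring D, C-a is alpha to the acid-level C-f, C-b/C-c are beta/alpha to the ring F carbonyl, and C-d is a carbinol next to the ketone-level C-e, so ring D is a latent enolate + enoate + aldehyde triad.
4. Ring C: Barbier 2-(ethoxycarbonyl)allylation of the ring B ketone gives the spiro α-methylene lactone that serves as regiospecific enolate precursor. The ring B stereocentres (C–OH, axial C-methyl, tertiary carbinol) come from a temporary 1,2-dioxane bridge, formed by hydroperoxide oxa-Michael addition to the carvone enone and reduced later to the two hydroxyls.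
5. Ring A and the ring B quaternary carbon: (R)-carvone, alpha-prime formylation, acrylate Michael addition, aldehyde reduction/lactonisation. Order of ring formation: B (carvone), A, temporary peroxide ring, C, then D/E/F together.

Key step: step 10

Remark: 2,2-dimethoxypropanal (17) is taken as not commercially available and is made in step 9 from commercial methyl 2,2-dimethoxypropanoate (16).

**Route**

Step 1
Reactants: 1 (R)-(−)-carvone; 2 2,2,2-trifluoroethyl formate
Product: 3 6-(hydroxymethylidene)carvone
Conditions: LiN(i-Pr)2 (1.1 equiv), THF, −78 °C; then 2 (1.5 equiv), −78 → 0 °C; aq. HCl work-up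
Reagents that add atoms: none
Why: Kinetic deprotonation of the cross-conjugated enone takes place at the alpha-prime CH2 and Claisen-type C-formylation with the activated formate should give the chelated hydroxymethylidene ketone, the carvone stereocentre being untouched.

Step 2
Reactants: 3 6-(hydroxymethylidene)carvone; 4 methyl acrylate
Product: 5 formyl keto ester
Conditions: DBU (0.1 equiv), MeCN, 0 °C → rt
Reagents that add atoms: none
Why: Base-catalysed Michael addition of the 2-formyl ketone (a 1,3-dicarbonyl donor) creates the quaternary carbon, the acrylate approaching the planar enolate anti to the neighbouring isopropenyl group, so that the propanoate chain ends trans and the formyl group cis to it.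

Step 3
Reactants: 5 formyl keto ester
Product: 7 spiro δ-lactone enone, via hydroxy ester 6 (not isolated)
Conditions: NaBH4 (0.35 equiv), MeOH/CH2Cl2 (1:1), −78 °C; then CSA (cat.), CH2Cl2, rt
Reagents that add atoms: none
Why: At low temperature NaBH4 should reduce the aldehyde much faster than the conjugated ketone or the ester (chemoselective carbonyl reduction), and the neopentyl alcohol then lactonises onto the methyl ester under acid catalysis to close ring A.

Step 4
Reactants: 7 spiro δ-lactone enone
Product: 8 triethylsilyl peroxide
Conditions: Co(acac)2 (5 mol %), Et3SiH (2 equiv), O2 (1 atm), ClCH2CH2Cl, rt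
Reagents that add atoms: dioxygen `O=O`; triethylsilane `CC[SiH](CC)CC`
Why: Cobalt-catalysed Mukaiyama–Isayama silylperoxidation proceeds by hydrogen-atom transfer to the electron-rich 1,1-disubstituted alkene (Markovnikov tertiary radical trapped by O2 and silylated) and should leave the electron-poor trisubstituted enone alone.

Step 5
Reactants: 8 triethylsilyl peroxide
Product: 10 peroxide-bridged ketone, via hydroperoxide 9 (not isolated)
Conditions: n-Bu4NF/AcOH (1:1, 1.2 equiv), THF, 0 °C; then Et2NH (0.2 equiv), CF3CH2OH, rt
Reagents that add atoms: none
Why: Fluoride frees the hydroperoxide, which adds intramolecularly to the enone beta-carbon (amine-catalysed peroxy-oxa-Michael addition, 6-exo) necessarily on the face of its own tether, so the new C–O centre is cis to the side chain; the alpha-methyl centre equilibrates under the basic conditions to the equatorial position of the chair–chair 2,3-dioxabicyclo[3.3.1]nonane, cis to the new C–O bond as the target requires.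

Step 6
Reactants: 10 peroxide-bridged ketone; 11 ethyl 2-(bromomethyl)acrylate
Product: 13 spiro α-methylene lactone, via hydroxy ester 12 (not isolated)
Conditions: In powder (1.5 equiv), THF/sat. aq. NH4Cl, rt; then TsOH·H2O (cat.), benzene, rt
Reagents that add atoms: none
Why: Barbier-type 2-(alkoxycarbonyl)allylation of the ketone (Dreiding–Schmidt α-methylene-γ-butyrolactone synthesis) should take place from the exo face, because the endo face of the carbonyl is covered by the peroxide bridge, so the new C–C bond is anti and the tertiary oxygen syn to the bridge; acid then closes ring C.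

Step 7
Reactants: 13 spiro α-methylene lactone
Product: 14 diol
Conditions: Zn dust (10 equiv), AcOH/THF (1:4), rt
Reagents that add atoms: none
Why: Zn/AcOH reduces the dialkyl peroxide O–O bond (standard peroxide-to-diol reduction) without touching the lactones or the α-methylene group, and so releases the secondary and the tertiary hydroxyl with their configurations already fixed.

Step 8
Reactants: 14 diol
Product: 15 bis(triethylsilyl) ether
Conditions: Et3SiOTf (3 equiv), 2,6-lutidine (5 equiv), CH2Cl2, −78 → 0 °C
Reagents that add atoms: triethylsilyl trifluoromethanesulfonate `CC[Si](CC)(CC)OS(=O)(=O)C(F)(F)F`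
Why: The silyl triflate silylates both the secondary and the hindered tertiary alcohol (silyl ether formation), so that no acidic O–H can quench the enolates of step 10.

Step 9
Reactants: 16 methyl 2,2-dimethoxypropanoate
Product: 17 2,2-dimethoxypropanal
Conditions: i-Bu2AlH (1.05 equiv), CH2Cl2, −78 °C; aq. potassium sodium tartrate work-up; used as a solution
Reagents that add atoms: none
Why: Half-reduction of the ester stops at the aldehyde level because the alpha-alkoxy groups stabilise the tetrahedral aluminate until work-up, and the aldehyde formed has no alpha-hydrogen and cannot enolise.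

Step 10
Reactants: 15 bis(triethylsilyl) ether; 18 tert-butyl (E)-but-2-enoate; 17 2,2-dimethoxypropanal
Product: 21 Michael–aldol adduct, via lactone enolate 19 (not isolated), via ester enolate 20 (not isolated)
Conditions: LiBH(s-Bu)3 (1.05 equiv), THF, −78 °C, 15 added slowly; then 18 (1.1 equiv), −78 → −40 °C; then 17 (1.5 equiv), −78 °C; AcOH quench at −78 °C
Reagents that add atoms: none
Why: Hydride from LiBH(s-Bu)3 adds 1,4 to the exocyclic methylene of 15 and gives regiospecifically the tetrasubstituted lithium lactone enolate 19 (the ring A lactone is not enolised); 19 adds to the β-carbon of 18 (Michael addition, bond C-a–C-b) and the resulting ester enolate 20 adds to the non-enolisable aldehyde 17 (aldol addition, bond C-c–C-d). The closest known reaction type is the three-component tandem Michael–aldol coupling of a lithium enolate, an enoate and an aldehyde, started here by the known conjugate reduction of an α-methylene lactone to its enolate. No ring is closed in this step: its task is to add the last seven carbons and to set the four contiguous stereocentres C-a to C-d, after which rings D, E and F close by themselves in step 11. C-a is controlled by approach of 18 to the enolate face turned away from the quaternary spiro carbon of rings A/B, and C-b by the closed, lithium-bridged eight-membered transition state, in which the s-cis (E)-enoate places its methyl group anti to the enolate C=C bond. C-c is controlled by allylic 1,3-strain in the (Z)-enolate 20 (the C-b hydrogen lies in the enolate plane and 17 enters anti to the quaternary C-a), and C-d by the aldol transition state, where the gauche repulsion between the two very large groups on the bond being formed and lithium chelation by a methoxy group of 17 should favour the 2,3-anti adduct. The step needs 1,4- over 1,2-addition and no oligomerisation, secured by the tert-butyl ester, one equivalent of 18 and low temperature; the anti aldol at C-d is the least certain element.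

Step 11
Reactants: 21 Michael–aldol adduct
Product: 23 chermebilaene B, via seco keto acid 22 (not isolated)
Conditions: CF3CO2H/CH2Cl2/H2O (20:78:2), 0 °C → rt; evaporate; then PPTS (cat.), 4 Å molecular sieves, toluene, 60 °C
Reagents that add atoms: water `O`
Why: Aqueous acid removes both silyl ethers, the tert-butyl ester and the dimethyl ketal, and the freed γ-keto acid/hydroxy lactone array should then close by acid-catalysed lactol formation, ketalisation and orthoesterification (the closure known for caged orthoesters of polyols): ring F by 5-exo attack of the carboxyl oxygen on the ketone carbon C-e, ring D by 6-exo attack of the C-d hydroxyl on the ring C lactone carbonyl C-f, and ring E by 5-exo capture of the activated C-f by the lactol oxygen; the two new stereocentres C-e and C-f have no choice, because rings D, E and F can only be cis-fused around C-d and ring C.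

**Compound list**

    1 | (R)-(−)-carvone, (5R)-2-methyl-5-(prop-1-en-2-yl)cyclohex-2-en-1-one | CC1=CC[C@@H](C(C)=C)CC1=O | starting material
    2 | 2,2,2-trifluoroethyl formate | O=COCC(F)(F)F | starting material
    3 | 6-(hydroxymethylidene)carvone, chelated enol of 6-formylcarvone (enol OH cis to the ring C=O), ring stereocentre as in 1 | CC1=CC[C@@H](C(C)=C)/C(=C/O)C1=O | intermediate
    4 | methyl acrylate | C=CC(=O)OC | starting material
    5 | methyl 3-[1-formyl-3-methyl-2-oxo-6-(prop-1-en-2-yl)cyclohex-3-en-1-yl]propanoate, formyl cis and propanoate chain trans to isopropenyl | CC1=CC[C@@H](C(C)=C)[C@](C=O)(CCC(=O)OC)C1=O | intermediate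
    6 | methyl 3-[1-(hydroxymethyl)-3-methyl-2-oxo-6-(prop-1-en-2-yl)cyclohex-3-en-1-yl]propanoate, hydroxymethyl cis to isopropenyl | CC1=CC[C@@H](C(C)=C)[C@](CO)(CCC(=O)OC)C1=O | intermediate
    7 | 8-methyl-11-(prop-1-en-2-yl)-2-oxaspiro[5.5]undec-8-ene-3,7-dione (rings A and B), ring A O–CH2 cis to isopropenyl | CC1=CC[C@@H](C(C)=C)[C@]2(CCC(=O)OC2)C1=O | intermediate
    8 | 7 with the isopropenyl group converted into 2-(triethylsilylperoxy)propan-2-yl | CC1=CC[C@@H](C(C)(C)OO[Si](CC)(CC)CC)[C@]2(CCC(=O)OC2)C1=O | intermediate
    9 | tertiary hydroperoxide, 11-(2-hydroperoxypropan-2-yl)-8-methyl-2-oxaspiro[5.5]undec-8-ene-3,7-dione | CC1=CC[C@@H](C(C)(C)OO)[C@]2(CCC(=O)OC2)C1=O | intermediate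
    10 | peroxide-bridged ketone: O–O joins the former enone beta-carbon and the CMe2 carbon (2,3-dioxabicyclo[3.3.1]nonane on ring B), C-methyl equatorial and cis to the C–O bond, ring A spiro as in 7 | C[C@H]1[C@@H](OOC3(C)C)C[C@@H]3[C@]2(CCC(=O)OC2)C1=O | intermediate
    11 | ethyl 2-(bromomethyl)acrylate | C=C(CBr)C(=O)OCC | starting material
    12 | tertiary alcohol from exo addition to 10, carrying CH2C(=CH2)CO2Et; OH syn to the peroxide bridge | C[C@H]1[C@@H](OOC3(C)C)C[C@@H]3[C@]2(CCC(=O)OC2)[C@]1(O)CC(=C)C(=O)OCC | intermediate
    13 | spiro α-methylene-γ-butyrolactone (ring C) on the peroxide-bridged ring B; lactone O syn and ring CH2 anti to the peroxide bridge | C[C@H]1[C@@H](OOC3(C)C)C[C@@H]3[C@]2(CCC(=O)OC2)[C@]12CC(=C)C(=O)O2 | intermediate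
    14 | diol: ring B with secondary OH cis to the C-methyl, 2-hydroxypropan-2-yl group, spiro rings A and C (α-methylene lactone) | C[C@H]1[C@@H](O)C[C@@H](C(C)(C)O)[C@]2(CCC(=O)OC2)[C@]12CC(=C)C(=O)O2 | intermediate
    15 | bis(triethylsilyl) ether of 14 | C[C@H]1[C@@H](O[Si](CC)(CC)CC)C[C@@H](C(C)(C)O[Si](CC)(CC)CC)[C@]2(CCC(=O)OC2)[C@]12CC(=C)C(=O)O2 | intermediate
    16 | methyl 2,2-dimethoxypropanoate | COC(=O)C(C)(OC)OC | starting material
    17 | 2,2-dimethoxypropanal | O=CC(C)(OC)OC | intermediate
    18 | tert-butyl (E)-but-2-enoate | C/C=C/C(=O)OC(C)(C)C | starting material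
    19 | lithium enolate of the α-methyl ring C lactone derived from 15 | C[C@H]1[C@@H](O[Si](CC)(CC)CC)C[C@@H](C(C)(C)O[Si](CC)(CC)CC)[C@]2(CCC(=O)OC2)[C@]12CC(C)=C([O-])O2.[Li+] | intermediate
    20 | lithium (Z)-enolate of the tert-butyl ester Michael adduct (O–Li cis to C-b), C-a and C-b as in 23 | C[C@H]1[C@@H](O[Si](CC)(CC)CC)C[C@@H](C(C)(C)O[Si](CC)(CC)CC)[C@]2(CCC(=O)OC2)[C@]12C[C@@](C)(C(=O)O2)[C@@H](C)/C=C(/OC(C)(C)C)[O-].[Li+] | intermediate
    21 | Michael–aldol adduct: ring C lactone with quaternary C-a; C-b methyl, C-c tert-butyl ester, C-d hydroxyl (2,3-anti), C-e as dimethyl ketal; configurations C-a to C-d as in 23 | C[C@H]1[C@@H](O[Si](CC)(CC)CC)C[C@@H](C(C)(C)O[Si](CC)(CC)CC)[C@]2(CCC(=O)OC2)[C@]12C[C@@](C)(C(=O)O2)[C@@H](C)[C@@H](C(=O)OC(C)(C)C)[C@H](O)C(C)(OC)OC | intermediate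
    22 | seco keto acid: free carboxylic acid at C-c, free C-d hydroxyl, methyl ketone at C-e, spiro γ-lactone at C-f, both ring B hydroxyls free | C[C@H]1[C@@H](O)C[C@@H](C(C)(C)O)[C@]2(CCC(=O)OC2)[C@]12C[C@@](C)(C(=O)O2)[C@@H](C)[C@@H](C(=O)O)[C@H](O)C(C)=O | intermediate
    23 | chermebilaene B | C[C@H]1[C@@H](O)C[C@@H](C(C)(C)O)[C@]2(CCC(=O)OC2)[C@]12C[C@]1(C)[C@@H](C)[C@H]3C(=O)O[C@@]4(C)O[C@@]1(O[C@@H]34)O2 | target

**Step count and risks**

Total steps: 11. Longest linear sequence: 10 steps (steps 1–8, 10, 11); step 9 is a one-step side branch.

Step 10 is the most likely to fail. The tetrasubstituted enolate 19 may add too slowly to the β-substituted ester 18, so that proton transfer to the ring A lactone or oligomerisation of 18 takes over, and the aldol may discriminate poorly between syn and anti at C-d. The fallback replaces the aldehyde by an acceptor that already carries C-d at the ketone level, so that the enolate has to form only one intermolecular C–C bond and the carbinol centre is set afterwards by reduction. It sets out from 15 and 16 and rejoins the route at 21. Claisen condensation of tert-butyl acetate with 16 (LiN(i-Pr)2, THF, −78 °C) should give tert-butyl 4,4-dimethoxy-3-oxopentanoate F1. Knoevenagel condensation with acetaldehyde (piperidinium acetate) should give the doubly activated alkylidene β-keto ester tert-butyl 2-(2,2-dimethoxypropanoyl)but-2-enoate F2. Enolate 19, generated from 15 as in step 10, should add to the far more electrophilic F2 to give the β-keto ester Michael adduct F3, whose acidic C-c centre settles by equilibration. Reduction of the ketone under non-chelating Felkin–Anh conditions (n-Bu4NBH4, CH2Cl2/MeOH, −78 °C) should then give 21; chelation-controlled Zn(BH4)2 is the alternative if the opposite carbinol configuration results.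

Step 11 is the second risk. Closure of the cage may stall at the hydroxy-lactol stage because of an unfavourable orthoester equilibrium, or the acid may dehydrate the β-hydroxy acid or ionise the tertiary alcohol. The fallback closes the cage under base by an alkoxide relay that ends in an irreversible lactonisation, which needs a methyl ester. It sets out from 15 and comes back at 23. The step 10 sequence run with methyl (E)-crotonate in place of 18 should give, through 19 and the methyl ester enolate F4, the methyl ester adduct F5. AcOH/THF/H2O (40 °C) should remove the silyl ethers and the ketal to give the trihydroxy keto methyl ester F6. Catalytic DBU in toluene should then let the C-d alkoxide add to the ring C lactone carbonyl, the hemiorthoester alkoxide add to the methyl ketone, and the hemiketal alkoxide displace methoxide from the ester, giving 23. Under these conditions the C-d centre, alpha to the ketone, can also equilibrate through the enediol, so an epimer at C-d would be drawn into the same product.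

Step 6 is the third risk. The zerovalent metal may reduce the peroxide bridge before the slow addition to the hindered ketone takes place. The fallback changes the order of events so that the organometallic step meets no peroxide. It sets out from 10 and comes back at 15. Zn/AcOH should give the diol ketone F7 and Et3SiOTf/2,6-lutidine its bis(triethylsilyl) ether F8. A Reformatsky-type addition of the zinc reagent from 11 (activated Zn, THF, 50 °C), axial on the chair that carries the side chain equatorial and therefore from the same face as in step 6, should give the hydroxy ester F9, which lactonises in the flask to 15. The axial methyl group alpha to the ketone in F7 and F8 would have to be carried through under strictly neutral conditions to avoid epimerisation.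

Further compounds

    F1 | step 10 | tert-butyl 4,4-dimethoxy-3-oxopentanoate | CC(OC)(OC)C(=O)CC(=O)OC(C)(C)C
    F2 | step 10 | tert-butyl 2-(2,2-dimethoxypropanoyl)but-2-enoate (methyl trans to the ester) | C/C=C(/C(=O)OC(C)(C)C)C(=O)C(C)(OC)OC
    F3 | step 10 | β-keto ester Michael adduct of 19 and F2 (C-d as ketone) | C[C@H]1[C@@H](O[Si](CC)(CC)CC)C[C@@H](C(C)(C)O[Si](CC)(CC)CC)[C@]2(CCC(=O)OC2)[C@]12C[C@@](C)(C(=O)O2)[C@@H](C)[C@@H](C(=O)OC(C)(C)C)C(=O)C(C)(OC)OC
    F4 | step 11 | lithium (Z)-enolate of the methyl ester Michael adduct | C[C@H]1[C@@H](O[Si](CC)(CC)CC)C[C@@H](C(C)(C)O[Si](CC)(CC)CC)[C@]2(CCC(=O)OC2)[C@]12C[C@@](C)(C(=O)O2)[C@@H](C)/C=C(/OC)[O-].[Li+]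
    F5 | step 11 | methyl ester analogue of 21 | C[C@H]1[C@@H](O[Si](CC)(CC)CC)C[C@@H](C(C)(C)O[Si](CC)(CC)CC)[C@]2(CCC(=O)OC2)[C@]12C[C@@](C)(C(=O)O2)[C@@H](C)[C@@H](C(=O)OC)[C@H](O)C(C)(OC)OC
    F6 | step 11 | trihydroxy keto methyl ester (methyl ester of 22) | C[C@H]1[C@@H](O)C[C@@H](C(C)(C)O)[C@]2(CCC(=O)OC2)[C@]12C[C@@](C)(C(=O)O2)[C@@H](C)[C@@H](C(=O)OC)[C@H](O)C(C)=O
    F7 | step 6 | diol ketone from reduction of the peroxide bridge of 10 | C[C@H]1[C@@H](O)C[C@@H](C(C)(C)O)[C@]2(CCC(=O)OC2)C1=O
    F8 | step 6 | bis(triethylsilyl) ether of F7 | C[C@H]1[C@@H](O[Si](CC)(CC)CC)C[C@@H](C(C)(C)O[Si](CC)(CC)CC)[C@]2(CCC(=O)OC2)C1=O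
    F9 | step 6 | tertiary hydroxy ester from addition of the zinc reagent of 11 to F8 | C[C@H]1[C@@H](O[Si](CC)(CC)CC)C[C@@H](C(C)(C)O[Si](CC)(CC)CC)[C@]2(CCC(=O)OC2)[C@]1(O)CC(=C)C(=O)OCC
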